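**Plan**

- Numbering is that of the dihydronaphthalene: C1 (aryl), C2 (CH2OAc), C3 (CHO), C3=C4, ring A fused at C4a–C8a (C6 OMe, C7 OH); ring B is C1–C2–C3–C4–C4a–C8a.
- Retrosynthesis: CH2OAc and CHO go back to an ester and an amide carbonyl joined by prolinol. Cutting C1–C8a (the C2 hydrogen returning to C8a) opens ring B to an E,E-bis(vanillylidene)succinate. The two benzylidene C=C bonds are then cut to MOM-vanillin (twice) and dimethyl succinate.
- Enabling feature: C8a=C4a of ring A, C4=C3 and C2=C1 are the hexatriene of a dibenzylidenesuccinate. Ring A and the C1 aryl group are the same vanillyl unit, so one aldehyde builds the whole diene.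
- Forward: two Stobbe condensations join the chain, the prolinol bridge is closed as an eight-membered amide ester, irradiation closes ring B, and the bridge is opened and its carbonyls taken to CH2OAc and CHO.
- Stereochemistry: C1 comes from the helical sense the prolinol bridge imposes on the diene. The photochemical sequence delivers C2 cis to C1, so C2 is equilibrated to trans (1S,2R) with methoxide while still α to an ester.

Key step: step 7

Assumption: the prolinol bridge is taken to hold the diene of 11 in one helix; the prolinol enantiomer is chosen to deliver the M helix (negative C1=C2–C3=C4 torsion), the sense that closes to 1S.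

Ar = 3-methoxy-4-(methoxymethoxy)phenyl.

**Route**

Step 1
Reactants: 1 vanillin
Product: 2 3-methoxy-4-(methoxymethoxy)benzaldehyde
Conditions: MOMCl, K2CO3, acetone, 0 °C to rt
Reagents that add atoms: chloromethyl methyl ether, COCCl
Why: Williamson-type O-alkylation of the phenoxide by the α-chloro ether gives an acetal-protected phenol that should survive the basic condensations, the irradiation and the hydride steps and be removable with mild acid at the end.

Step 2
Reactants: 2 3-methoxy-4-(methoxymethoxy)benzaldehyde; 3 dimethyl succinate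
Product: 4 (E)-3-(methoxycarbonyl)-4-Ar-but-3-enoic acid
Conditions: NaOMe, MeOH, reflux; then cold 1 M HCl to pH 3
Reagents that add atoms: none
Why: Stobbe condensation of the succinate enolate with the aryl aldehyde should give the half-ester with the aryl group trans to CO2Me (E), the geometry this reaction generally delivers.

Step 3
Reactants: 4 (E)-3-(methoxycarbonyl)-4-Ar-but-3-enoic acid
Product: 5 dimethyl (E)-2-(Ar-methylidene)succinate
Conditions: MeI, K2CO3, DMF, rt
Reagents that add atoms: iodomethane, CI
Why: SN2 methylation of the carboxylate re-forms the diester without acid (MOM safe), so that the remaining CH2 can be enolised for a second condensation.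

Step 4
Reactants: 5 dimethyl (E)-2-(Ar-methylidene)succinate; 2 3-methoxy-4-(methoxymethoxy)benzaldehyde
Product: 7 (2E,3E)-2,3-bis(Ar-methylidene)succinic acid, via monomethyl ester 6 (not isolated)
Conditions: NaOMe, MeOH, reflux; then aq. NaOH, reflux; then cold 1 M HCl to pH 3
Reagents that add atoms: sodium hydroxide, [Na+].[OH-]
Why: A second Stobbe condensation at the CH2 of 5 installs the second E-benzylidene group (aryl trans to its own carboxyl), and saponification of the remaining conjugated methyl ester in the same pot gives the E,E-diacid, which should be purified by crystallisation.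

Step 5
Reactants: 7 (2E,3E)-2,3-bis(Ar-methylidene)succinic acid; 8 prolinol
Product: 10 (2E,3E)-4-[2-(hydroxymethyl)pyrrolidin-1-yl]-4-oxo-2,3-bis(Ar-methylidene)butanoic acid, via cyclic anhydride 9 (not isolated)
Conditions: DCC, CH2Cl2, 0 °C to rt, dark, filter; then prolinol (the enantiomer that delivers (1S,2S)-13 in step 7), Et3N, THF, 0 °C; aq. citric acid wash
Reagents that add atoms: none
Why: Carbodiimide dehydration closes the five-membered anhydride without touching the alkene geometry, and the secondary amine of prolinol, far more nucleophilic than its hydroxyl, opens the symmetrical anhydride at either carbonyl to the same amide acid.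

Step 6
Reactants: 10 amide acid
Product: 11 prolinol-bridged eight-membered cyclic amide ester of 7 (both benzylidene groups E; M helix)
Conditions: 2-chloro-1-methylpyridinium iodide, Et3N, CH2Cl2, reflux, slow addition (0.002 M), dark
Reagents that add atoms: none
Why: Mukaiyama lactonisation, in which the acyloxypyridinium salt of the acid is trapped by the primary hydroxyl under high dilution; the cis-disposed carboxyl carbons on the twisted diene favour the eight-membered ring, in which the prolinol stereocentre should set the helical sense.

Step 7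
Reactants: 11 cyclic amide ester
Product: 13 (1S,2S)-cis-1-Ar-6-methoxy-7-(methoxymethoxy)-1,2-dihydronaphthalene with C3 amide and C2 ester still bridged by the prolinol, via 1,8a-dihydronaphthalene 12 (not isolated)
Conditions: hν (350 nm, Pyrex), degassed toluene (0.005 M), 25 °C; then dark, 40 °C
Reagents that add atoms: none
Why: Excitation of the twisted E,E-diene lets C8a=C4a of the vanillyl ring on the amide half, C4=C3 and C2=C1 react as a hexatriene in a photochemically allowed conrotatory 6π electrocyclisation that forms C1–C8a and closes ring B (six-membered carbocycle) as the 1,8a-dihydronaphthalene 12, and a thermal suprafacial [1,5]-hydrogen shift from C8a to C2 then restores ring A. The closest known reaction type is the photocyclisation of E,E-dibenzylidenesuccinic anhydrides, imides and amino-alcohol-bridged amide esters to 1-aryl-1,2-dihydronaphthalenes. C1 is controlled by the prolinol bridge, whose hand is chosen to hold the diene in the M helix so that C8a bonds to the Re face of C1 and gives 1S. C2 is controlled by the pericyclic sequence itself: the pendant aryl group is the inside substituent of the E-configured C1 terminus, so conrotation puts H1 and H8a on the same face and the suprafacial shift carries H8a to that face of C2, which makes H1 and H2 cis (1S,2S) and is why step 8 is needed. The step needs the ring of the amide half to attack the benzylidene carbon of the ester half, which should be favoured because that carbon is the β-position of the more electron-poor cinnamate unit while the attacking ring sits on the less withdrawing cinnamamide unit; either mode builds the same skeleton with the same C1 configuration because both aryl groups are identical. Closure at the ring carbon para to OMe (not the one flanked by OMe and the side chain) is secured sterically, and degassing keeps 12 from being oxidised to the arylnaphthalene.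

Step 8
Reactants: 13 cis-bridged dihydronaphthalene
Product: 15 methyl (1S,2R)-trans-1-Ar-3-{[2-(hydroxymethyl)pyrrolidin-1-yl]carbonyl}-6-methoxy-7-(methoxymethoxy)-1,2-dihydronaphthalene-2-carboxylate, via cis methyl ester 14 (not isolated)
Conditions: NaOMe (0.3 equiv), MeOH/THF, 0 °C to rt, Ar; aq. NH4Cl
Reagents that add atoms: methanol, CO
Why: Methoxide opens the strained medium-ring lactone by transesterification and reversibly deprotonates C2 α to the ester, which should settle in the trans arrangement (C1 aryl and C2 ester both pseudoaxial), the thermodynamic preference of 1-aryl-1,2-dihydronaphthalene-2-carboxylates, while the non-acidic C1 keeps its configuration.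

Step 9
Reactants: 15 trans methyl ester
Product: 16 (1S,2R)-trans-2-(hydroxymethyl) 3-carboxamide diol
Conditions: LiBH4, THF, 0 °C to rt; aq. NH4Cl
Reagents that add atoms: none
Why: Chemoselective borohydride reduction takes the saturated methyl ester to the primary alcohol and should leave the conjugated tertiary amide, the C3=C4 bond and the MOM ethers alone, after which C2 can no longer epimerise.

Step 10
Reactants: 16 diol
Product: 17 diacetate (C2 CH2OAc and prolinol CH2OAc)
Conditions: Ac2O, pyridine, DMAP (cat.), CH2Cl2, 0 °C to rt
Reagents that add atoms: acetic anhydride, CC(=O)OC(C)=O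
Why: DMAP-catalysed acylation of both primary alcohols installs the acetate of the target and masks the prolinol hydroxyl, which would otherwise consume the zirconium hydride.

Step 11
Reactants: 17 diacetate
Product: 18 (1S,2R)-2-(acetoxymethyl)-1-Ar-6-methoxy-7-(methoxymethoxy)-1,2-dihydronaphthalene-3-carbaldehyde
Conditions: Cp2Zr(H)Cl (2.5 equiv), THF, rt; then H2O, SiO2
Reagents that add atoms: none
Why: Hydrozirconation of the tertiary amide carbonyl gives a zirconated hemiaminal that does not reduce further and collapses on aqueous work-up to the conjugated aldehyde and the amine, a reduction known to spare esters, acetals and conjugated C=C bonds.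

Step 12
Reactants: 18 bis-MOM acetoxy aldehyde
Product: 19 target, (1S,2R)-2-(acetoxymethyl)-7-hydroxy-1-(4-hydroxy-3-methoxyphenyl)-6-methoxy-1,2-dihydronaphthalene-3-carbaldehyde
Conditions: TFA, CH2Cl2, H2O (5 equiv), 0 °C
Reagents that add atoms: none
Why: Acid-catalysed hydrolysis of the two aryl MOM acetals, far more labile than the primary acetate, under non-nucleophilic conditions should free both phenols without acetal formation at the aldehyde or acetate exchange, and neither stereocentre is enolisable.

**Compound list**

1 | vanillin | COc1cc(C=O)ccc1O | starting material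
2 | 3-methoxy-4-(methoxymethoxy)benzaldehyde | COCOc1ccc(C=O)cc1OC | intermediate
3 | dimethyl succinate | COC(=O)CCC(=O)OC | starting material
4 | (E)-3-(methoxycarbonyl)-4-[3-methoxy-4-(methoxymethoxy)phenyl]but-3-enoic acid | COC(=O)/C(CC(=O)O)=C/c1ccc(OCOC)c(OC)c1 | intermediate
5 | dimethyl (E)-2-[3-methoxy-4-(methoxymethoxy)benzylidene]succinate | COC(=O)/C(CC(=O)OC)=C/c1ccc(OCOC)c(OC)c1 | intermediate
6 | (2E,3E)-2,3-bis[3-methoxy-4-(methoxymethoxy)benzylidene]succinic acid monomethyl ester | COC(=O)/C(=C/c1ccc(OCOC)c(OC)c1)C(=C/c1ccc(OCOC)c(OC)c1)\C(=O)O | intermediate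
7 | (2E,3E)-2,3-bis[3-methoxy-4-(methoxymethoxy)benzylidene]succinic acid | OC(=O)/C(=C/c1ccc(OCOC)c(OC)c1)C(=C/c1ccc(OCOC)c(OC)c1)\C(=O)O | intermediate
8 | pyrrolidin-2-ylmethanol (prolinol as a single enantiomer; the pyrrolidine stereocentre is drawn without its configuration throughout) | OCC1CCCN1 | starting material
9 | (3E,4E)-3,4-bis[3-methoxy-4-(methoxymethoxy)benzylidene]oxolane-2,5-dione | COCOc1ccc(/C=C2/C(=O)OC(=O)/C2=C/c3ccc(OCOC)c(OC)c3)cc1OC | intermediate
10 | (2E,3E)-4-[2-(hydroxymethyl)pyrrolidin-1-yl]-2,3-bis[3-methoxy-4-(methoxymethoxy)benzylidene]-4-oxobutanoic acid | COCOc1ccc(/C=C(/C(=O)N2CCCC2CO)C(=C/c2ccc(OCOC)c(OC)c2)\C(=O)O)cc1OC | intermediate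
11 | prolinol-bridged eight-membered cyclic amide ester of 7 (pyrrolidine N acylated by one carboxyl, prolinol CH2O by the other; both benzylidene groups E; M helix of the diene) | COc1cc(/C=C2/C(=O)N3CCCC3COC(=O)/C2=C/c4ccc(OCOC)c(OC)c4)ccc1OCOC | intermediate
12 | 1,8a-dihydronaphthalene from conrotatory closure (H1 and H8a on the same face; C2=C3 and C4=C4a double bonds; bridge intact) | COc1cc([C@H]2[C@H]3C=C(OCOC)C(OC)=CC3=CC(C(=O)N3CCCC3COC4=O)=C24)ccc1OCOC | intermediate
13 | (1S,2S)-cis-1-aryl-1,2-dihydronaphthalene, C3 amide and C2 ester bridged by prolinol, 6-OMe, 7-OMOM | COc1cc([C@H]2c3cc(OCOC)c(OC)cc3C=C3C(=O)N4CCCC4COC(=O)[C@@H]23)ccc1OCOC | intermediate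
14 | methyl (1S,2S)-cis-1-aryl-3-{[2-(hydroxymethyl)pyrrolidin-1-yl]carbonyl}-6-methoxy-7-(methoxymethoxy)-1,2-dihydronaphthalene-2-carboxylate | COc1cc([C@H]2c3cc(OCOC)c(OC)cc3C=C(C(=O)N3CCCC3CO)[C@H]2C(=O)OC)ccc1OCOC | intermediate
15 | methyl (1S,2R)-trans-1-aryl-3-{[2-(hydroxymethyl)pyrrolidin-1-yl]carbonyl}-6-methoxy-7-(methoxymethoxy)-1,2-dihydronaphthalene-2-carboxylate | COc1cc([C@H]2c3cc(OCOC)c(OC)cc3C=C(C(=O)N3CCCC3CO)[C@@H]2C(=O)OC)ccc1OCOC | intermediate
16 | [(1S,2R)-1-aryl-2-(hydroxymethyl)-6-methoxy-7-(methoxymethoxy)-1,2-dihydronaphthalen-3-yl][2-(hydroxymethyl)pyrrolidin-1-yl]methanone | COc1cc([C@H]2c3cc(OCOC)c(OC)cc3C=C(C(=O)N3CCCC3CO)[C@@H]2CO)ccc1OCOC | intermediate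
17 | diacetate of 16 (C2 CH2OAc and prolinol CH2OAc), (1S,2R) | COc1cc([C@H]2c3cc(OCOC)c(OC)cc3C=C(C(=O)N3CCCC3COC(C)=O)[C@@H]2COC(C)=O)ccc1OCOC | intermediate
18 | (1S,2R)-2-(acetoxymethyl)-6-methoxy-7-(methoxymethoxy)-1-[3-methoxy-4-(methoxymethoxy)phenyl]-1,2-dihydronaphthalene-3-carbaldehyde | COc1cc([C@H]2c3cc(OCOC)c(OC)cc3C=C(C=O)[C@@H]2COC(C)=O)ccc1OCOC | intermediate
19 | (1S,2R)-2-(acetoxymethyl)-7-hydroxy-1-(4-hydroxy-3-methoxyphenyl)-6-methoxy-1,2-dihydronaphthalene-3-carbaldehyde | COc1cc([C@H]2c3cc(O)c(OC)cc3C=C(C=O)[C@@H]2COC(C)=O)ccc1O | target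

**Step count**

Total: 12 steps. Longest linear sequence: 12 steps (vanillin to 19); dimethyl succinate and prolinol enter at steps 2 and 5.

**Steps most likely to fail**

Step 7. The ring of the ester half may close instead of, or beside, that of the amide half, which would put the ester at C3 and the amide at C2. The fallback sets out from 11 and returns at 16 by an acyl-migration relay in place of direct use of the two carbonyls.
- Irradiation as in step 7 would then give the regioisomeric cis photoproduct F1.
- Cp2Zr(H)Cl in THF reduces its C2 tertiary amide, and hydrolytic work-up releases the cis formyl amino ester F2.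
- The freed pyrrolidine nitrogen of F2 takes over the C3 acyl group by O-to-N acyl migration through a five-membered transition state, giving the cis formyl hydroxy amide F3.
- Brief treatment with Et3N equilibrates the aldehyde α-centre to the trans formyl hydroxy amide F4.
- NaBH4 in MeOH at 0 °C reduces the aldehyde to diol 16, so both modes of ring closure converge on the same compound.

Step 6. Intermolecular acylation (oligomers) may win over closure of the eight-membered ring. The fallback sets out from anhydride 9 (made from 7 as in step 5) and returns at 11, closing the ring by alkylation instead of acylation.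
- Anhydride 9 is opened with 2-(chloromethyl)pyrrolidine hydrochloride (same hand as 8) and Et3N to the chloromethyl amide acid F5.
- Cs2CO3 with catalytic NaI in DMF at high dilution and 60 °C then closes the same ring by intramolecular SN2 attack of the caesium carboxylate on the CH2Cl carbon, giving 11.

Step 11. Hydrozirconation of the hindered conjugated amide may be slow, so that attack on the acetates or on C3=C4 competes. The fallback sets out from 16 and returns at 18, passing through the alcohol oxidation level.
- LiNH2BH3 in THF (0 °C to rt) reduces the tertiary amide of 16 to the allylic alcohol with loss of prolinol, giving the diol F6.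
- MnO2 in CH2Cl2 oxidises only the allylic alcohol, giving the hydroxy aldehyde F7.
- Ac2O and pyridine then give 18.

Further compounds
F1 | step 7 | (1S,2S)-cis-1-aryl-1,2-dihydronaphthalene with C3 ester and C2 amide bridged by prolinol (regioisomer of 13) | COc1cc([C@H]2c3cc(OCOC)c(OC)cc3C=C3C(=O)OCC4CCCN4C(=O)[C@@H]23)ccc1OCOC
F2 | step 7 | pyrrolidin-2-ylmethyl (1S,2S)-cis-1-aryl-2-formyl-6-methoxy-7-(methoxymethoxy)-1,2-dihydronaphthalene-3-carboxylate | COc1cc([C@H]2c3cc(OCOC)c(OC)cc3C=C(C(=O)OCC3CCCN3)[C@H]2C=O)ccc1OCOC
F3 | step 7 | (1S,2S)-cis-1-aryl-3-{[2-(hydroxymethyl)pyrrolidin-1-yl]carbonyl}-6-methoxy-7-(methoxymethoxy)-1,2-dihydronaphthalene-2-carbaldehyde | COc1cc([C@H]2c3cc(OCOC)c(OC)cc3C=C(C(=O)N3CCCC3CO)[C@H]2C=O)ccc1OCOC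
F4 | step 7 | (1S,2R)-trans-1-aryl-3-{[2-(hydroxymethyl)pyrrolidin-1-yl]carbonyl}-6-methoxy-7-(methoxymethoxy)-1,2-dihydronaphthalene-2-carbaldehyde | COc1cc([C@H]2c3cc(OCOC)c(OC)cc3C=C(C(=O)N3CCCC3CO)[C@@H]2C=O)ccc1OCOC
F5 | step 6 | (2E,3E)-4-[2-(chloromethyl)pyrrolidin-1-yl]-2,3-bis[3-methoxy-4-(methoxymethoxy)benzylidene]-4-oxobutanoic acid | COCOc1ccc(/C=C(/C(=O)N2CCCC2CCl)C(=C/c2ccc(OCOC)c(OC)c2)\C(=O)O)cc1OC
F6 | step 11 | [(1S,2R)-1-aryl-6-methoxy-7-(methoxymethoxy)-1,2-dihydronaphthalene-2,3-diyl]dimethanol | COc1cc([C@H]2c3cc(OCOC)c(OC)cc3C=C(CO)[C@@H]2CO)ccc1OCOC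
F7 | step 11 | (1S,2R)-1-aryl-2-(hydroxymethyl)-6-methoxy-7-(methoxymethoxy)-1,2-dihydronaphthalene-3-carbaldehyde | COc1cc([C@H]2c3cc(OCOC)c(OC)cc3C=C(C=O)[C@@H]2CO)ccc1OCOC
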